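Briarane numbering (C1–C20) is used throughout; α/β refer to the flat drawing in which the C15 methyl on C1 is β. The target is (1R,2S,3E,6S,7R,8R,9S,10S,11S,12R,14S,17R)-2,9,14-triacetoxy-6-chloro-11,12-epoxy-8-hydroxybriara-3,5(16)-dien-19,7-olide: 15-Me β, 2-OAc β, 9-OAc β, 10-H α, 14-OAc α, 11,12-epoxide α, 6-Cl α, 7-O α, 8-OH α.

## The problem

The skeleton is a cyclohexane (ring A: C1, C14, C13, C12, C11, C10) trans-fused through the quaternary C1 and C10 to a ten-membered ring (C1–C10), which carries a trans-fused γ-lactone on C7–C8. The ten-membered ring resists end-to-end closure. It must also hold an (E)-C3=C4 bond conjugated to the exocyclic C5=C16 methylene. Eleven stereocentres have to be set: those of ring A (C1, C10, C11, C12, C14) can be controlled on a chair; C2 and C9 flank the ring fusion and can be controlled from ring A only while they sit in a six-membered ring; C6, C7, C8 and C17 lie on the flexible macrocycle and must be relayed from one another. The allylic secondary chloride next to a diene (SN2', elimination), the trisubstituted epoxide (acid), the tertiary β-hydroxy lactone (retro-aldol, dehydration, epimerisable C17) and three acetates (base) will not survive rough treatment, so they must come late. The feature that allows a short cut is this: C8, an oxygen-bearing carbon, and C3 are transannular 1,6-partners of the ten-membered ring, and the unit C8(O)–C7–C6–C5(=C16)–C4=C3 is the exact retron of an oxy-Cope rearrangement. In the precursor, ring B (C1, C2, C3, C8, C9, C10) is a cyclohexane carrying an allenyl group on C3 and a vinyl carbinol on C8. The oxygens of ring B at C2, C8 and C9, with the methyl on C1, are the substitution pattern of a methoxy-methyl-p-benzoquinone, so the easier 6-6 skeleton is two steps from commercial materials.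

## Retrosynthesis

**C6–Cl (25 ⇒ 24 ⇒ 23).** The C6–Cl bond is cut first. It is traced to the 6β-alcohol 24 (SN2 inversion), and 24 to the C6 methylene of triacetate 23 by allylic C–H hydroxylation. C6 is the only sp3 allylic position of the C5=C16 bond, so site selectivity is intrinsic, and the labile chloride is made in the last step. The forward reactions must not transpose the allylic system.

**Acetates and epoxide (23 ⇒ 22 ⇒ 21 ⇒ 20).** The three acetates and the epoxide are removed to the tris-silyl ether 20. Epoxidation is placed on the free tetraol 21, where the 14α-hydroxyl and the C15 methyl both favour the α face of the only isolated trisubstituted alkene.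

**Lactone (20 ⇒ 19 ⇒ 17 + 18).** The C8–C17 bond is cut: an intramolecular Reformatsky addition of a C7-bound 2-bromopropanoate to the C8 ketone. This is preferred to an intermolecular propionate addition because the C7 oxygen then delivers C17 to one face of the ketone and fixes C8 and C17 relative to C7. The precursor 17 is an α-hydroxy ketone with no lactone and no C17–C19 carbons.

**Ring expansion, key cut (17 ⇒ 16 ⇒ 15).** The C5–C6 bond is cut and the C3–C8 bond is re-formed, the retro-oxy-Cope. This is preferred to cutting a ring bond of the macrocycle (C2–C3, C3=C4, C6–C7), because the precursor 15 is a rigid trans-decalin in which every stereocentre sits on a chair. The forward step gives the ten-membered ring, the (E)-alkene, the exocyclic methylene and a regiodefined C7 enolate at once. The forward reaction must pass through a chair transition state, which requires the vinyl group on C8 to be equatorial.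

**Vinyl carbinol (15 ⇒ 14 ⇒ 13 ⇒ 12).** The carbinol is not made by vinyl addition to ketone 12. The axial 9β-silyloxy group would send a nucleophile to the α face and give the axial vinyl epimer, which would rearrange to the (3Z) isomer. Instead the oxygen is brought in from the α face (epoxidation of the methylene compound 13), and the vinyl group is completed by one-carbon homologation of spiro-epoxide 14.

**Allene (12 ⇒ 11 ⇒ 9 + 10).** The C3–C4 bond is cut by a retro-propargyl-Claisen rearrangement. The enol ether oxygen on C8, which came from the quinone methoxy group, becomes the C8 carbonyl, and propargyl alcohol 10 supplies C4, C5 and C16. No enolate chemistry is needed on a ring that carries β-leaving groups.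

**Redox and protecting-group adjustments (9 ⇒ 8 ⇒ 7 ⇒ 6 ⇒ 5 ⇒ 4).** These comprise alkene migration in ring A to C11=C12, silylation, reduction of both quinone carbonyls (C9 under steric control by the C15 methyl, C2 under delivery from the free 14α-hydroxyl), desilylation and epimerisation of C10.

**Ring A (4 ⇒ 3 + 2; 2 ⇒ 1).** The C1–C14 and C10–C11 bonds are cut by a retro-Diels–Alder reaction. Quinone 3 supplies C1–C3, C8–C10 and C15 with all three ring-B oxygens. Dienol ether 2 (from enal 1) supplies C11–C14 and C20, and sets C14 relative to the quaternary C1 by the endo rule. The forward reaction must be regioselective and enantioselective.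

## Roads not taken

**Alternative 1:** the most obvious route. Cut C3=C4 and close the ten-membered ring by ring-closing metathesis of the seco-triene A1, built by chain extension from a ring-A cyclohexane. The forward key step is a diene–ene metathesis forming a medium ring. It tends to give the (Z)-alkene or to engage the wrong double bond of the 1,3-diene. The whole C6–C9 stereoarray must first be built on an open chain with little relay from ring A. The allylic chloride or its precursor must survive a ruthenium carbene. The chosen plan gets the (E)-alkene from a chair transition state and needs no macrocyclisation.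

**Alternative 2:** cut C3–C8 by a Grob-type fragmentation (8-alkoxide, C4 leaving group) of a linear tricycle A2, assembled by two Diels–Alder reactions of a brominated methyl-p-quinone with two oxygenated dienes. The assembly is very short and brings the C5 methyl and C7 oxygen with it. The drawbacks are three. The angular C8 oxygen has to be introduced afterwards through the bromide. Ring C of A2 carries two leaving groups next to two ketones and is prone to aromatise under any base. The natural endo/anti selectivities of the two cycloadditions give the wrong C7 configuration and a cis B/C fusion that fragments to the (3Z) alkene. The oxy-Cope route is irreversible without a leaving group and has no aromatisation channel.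

**Alternative 3:** cut C6–C7 and close the ring by an intramolecular Nozaki–Hiyama–Kishi-type γ-chloroallylation of the seco-aldehyde A3, which would set C6–Cl, C7–OH and the exocyclic methylene in the ring-closing step. It requires C8, C9 and C17 to be built acyclically beforehand, relies on an anti-selective γ-chloroallyl chromium addition that is poorly secured, and pays the full entropic cost of a ten-membered ring closure. The chosen plan closes the ring by a sigmatropic shift of a bicyclic precursor and adds the chloride last.

Key step: step 12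

Assumptions: quinone 3 is taken as purchasable. The (R)-oxazaborolidine is taken to give the enantiomer drawn; if the sense of induction is the opposite, its mirror image is used.

## Route

Step 1
Reactants: 1 (E)-pent-2-enal
Product: 2 (1E,3E)-1-(tert-butyldimethylsilyloxy)penta-1,3-diene
Conditions: TBSOTf, Et3N, Et2O, 0 °C to rt
Reagents that add atoms: tert-butyldimethylsilyl triflate, CC(C)(C)[Si](C)(C)OS(=O)(=O)C(F)(F)F
Why: γ-Deprotonation and O-silylation of the enal (dienol silyl ether formation); the s-trans dienolate gives the (1E) enol ether, and only the (3E) isomer is a competent diene in step 2.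

Step 2
Reactants: 3 2-methoxy-5-methyl-1,4-benzoquinone; 2 (1E,3E)-1-(tert-butyldimethylsilyloxy)penta-1,3-diene
Product: 4 cis-fused enedione, 5-(tert-butyldimethylsilyloxy)-2-methoxy-4a,8-dimethyl-4a,5,8,8a-tetrahydronaphthalene-1,4-dione (15-Me β, 10-H β, 14-OTBS α, 11-Me α)
Conditions: (R)-o-tolyl oxazaborolidine from α,α-diphenylprolinol, activated with Tf2NH (20 mol %), CH2Cl2, −78 °C
Reagents that add atoms: none
Why: Lewis-acid-catalysed enantioselective quinone Diels–Alder reaction; the methoxy-bearing double bond is a deactivated vinylogous ester, so the diene adds to C1=C10; binding of the acid to the more basic vinylogous-ester carbonyl (C2=O) makes C10 the electrophilic end, so the methyl-bearing diene terminus bonds to C10 and the silyloxy carbon to C1; endo addition puts 14-OTBS trans to the angular methyl, and the catalyst sets the absolute configuration.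

Step 3
Reactants: 4 cis-fused enedione
Product: 5 trans-fused enedione (10-H α; otherwise as 4)
Conditions: DBU (0.2 equiv), CH2Cl2, rt
Reagents that add atoms: none
Why: Base-mediated epimerisation through the C9 enolate; C10 is the only enolisable stereocentre (C1 is quaternary) and the trans ring fusion is expected to be the thermodynamic one.

Step 4
Reactants: 5 trans-fused enedione
Product: 6 14α-hydroxy trans-enedione
Conditions: HF·pyridine, THF, 0 °C to rt
Reagents that add atoms: none
Why: Fluoride-mediated desilylation under non-basic conditions (no retro-aldol of the β-hydroxy ketone); it frees the axial 14α-hydroxyl that steers the next reduction.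

Step 5
Reactants: 6 14α-hydroxy trans-enedione
Product: 7 2β,9β,14α-triol (methyl enol ether C3=C8 retained)
Conditions: LiAlH4, THF, −78 to 0 °C; aq. Rochelle salt
Reagents that add atoms: none
Why: Hydride reduction of both carbonyls; at C9 the β face is blocked by the 1,3-related pseudo-axial C15 methyl, so hydride enters from α (9β-OH); at C2 the vinylogous-ester carbonyl is reduced 1,2 by hydride delivered from the aluminate on the syn-axial 14α-oxygen (2β-OH, 1,3-anti to O14); the basic work-up keeps the acid-labile 3-methoxy-allylic alcohol intact.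

Step 6
Reactants: 7 2β,9β,14α-triol
Product: 8 2β,9β,14α-tris(tert-butyldimethylsilyl) ether
Conditions: TBSOTf, 2,6-lutidine, CH2Cl2, −78 to 0 °C
Reagents that add atoms: tert-butyldimethylsilyl triflate, CC(C)(C)[Si](C)(C)OS(=O)(=O)C(F)(F)F
Why: Silylation with the triflate under buffered conditions protects the three secondary alcohols, including the two hindered axial ones, without ionising the allylic C2–O bond.

Step 7
Reactants: 8 tris-silyl ether
Product: 9 Δ11(12) isomer of 8 (ring-A alkene at C11=C12, C13 is CH2)
Conditions: Pd(dba)2, P(t-Bu)3, i-PrCOCl (5 mol % each, Pd–H formed in situ), toluene, 50 °C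
Reagents that add atoms: none
Why: Palladium-hydride alkene isomerisation (hydropalladation, β-hydride elimination) by one position to the trisubstituted alkene; Pd should add at C12, remote from the neopentyl silyloxy-bearing C14, and eliminate H-11; the C11 stereocentre is removed.

Step 8
Reactants: 9 Δ11(12) tris-silyl methyl enol ether; 10 prop-2-yn-1-ol
Product: 12 3α-allenyl 8-ketone (trans-decalin; 2β,9β,14α-tris-OTBS), via propargyl enol ether 11 (not isolated)
Conditions: 10 (5 equiv), EtCO2H (cat.), xylene, 135 °C, removal of MeOH
Reagents that add atoms: none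
Why: Saucy–Marbet sequence: acid-catalysed exchange of the methyl enol ether gives propargyl enol ether 11, whose propargyl Claisen rearrangement forms C3–C4 and turns the C8 oxygen into the ketone; the new bond forms on the α face of C3 because the β-axial trajectory is blocked by the 1,3-diaxial C15 methyl, and the equatorial α-allenyl epimer is also the thermodynamic one.

Step 9
Reactants: 12 3α-allenyl 8-ketone
Product: 13 8-methylene compound
Conditions: Zn, CH2Br2, TiCl4, THF/CH2Cl2, 0 °C to rt
Reagents that add atoms: dibromomethane, BrCBr
Why: Takai–Lombardo methylenation; the reagent is not basic, so the β,γ-allenyl ketone is neither epimerised at C3 nor isomerised to the conjugated dienone.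

Step 10
Reactants: 13 8-methylene compound
Product: 14 spiro-epoxide (8α-O, C7 β)
Conditions: mCPBA (1.05 equiv), NaHCO3, CH2Cl2, −20 °C
Reagents that add atoms: 3-chloroperoxybenzoic acid, OOC(=O)c1cccc(Cl)c1
Why: Prilezhaev epoxidation of the exocyclic 1,1-disubstituted alkene from the α face (axial attack; the β face is shielded by the axial 9β-OTBS), which makes the C8–O bond axial and C7 equatorial; the ring-A alkene is flanked on both faces by syn-axial groups (C15 methyl, 14α-OTBS) and the allene is less nucleophilic, so both should react more slowly.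

Step 11
Reactants: 14 spiro-epoxide
Product: 15 8α-hydroxy-8β-vinyl-3α-allenyl trans-decalin (tertiary allylic alcohol)
Conditions: Me3S+ I−, n-BuLi, THF, −10 °C to rt
Reagents that add atoms: trimethylsulfonium iodide, C[S+](C)C.[I-]
Why: One-carbon homologation of a terminal epoxide to an allylic alcohol with excess dimethylsulfonium methylide (opening at the CH2 terminus, then ylide-mediated elimination of dimethyl sulfide); C8 is untouched, so 15 has an axial 8α-OH and an equatorial vinyl group trans to the equatorial allenyl group.

Step 12
Reactants: 15 8α-hydroxy-8β-vinyl-3α-allenyl trans-decalin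
Product: 17 7α-hydroxy-8-ketone of the bicyclo[8.4.0] core (3E,5(16),11-triene; 2β,9β,14α-tris-OTBS), via potassium enolate 16 (not isolated)
Conditions: KHMDS, 18-crown-6, THF, −78 to 0 °C; then 2-(phenylsulfonyl)-3-phenyloxaziridine, −78 °C; aq. NH4Cl
Reagents that add atoms: 2-(phenylsulfonyl)-3-phenyloxaziridine, O=S(=O)(c1ccccc1)N1OC1c1ccccc1
Why: Anionic oxy-Cope rearrangement: the potassium alkoxide is a 3-oxido-1,5-diene whose second ene is the C4=C5 bond of the allene, and the [3,3] shift forms C5–C6 as it breaks C3–C8, so ring B is expanded by C4–C7 to the ten-membered ring. The closest known reaction type is the ring expansion of trans-1,2-divinylcyclohexanolates to (E)-cyclodec-5-enones, with an allene as the 2π partner as in Cope rearrangements of 1,2,6-trienes. The ten-membered ring is therefore closed by a sigmatropic ring expansion, not by an end-to-end cyclisation. The (3E) geometry follows from the chair transition state enforced by the trans-diequatorial vinyl and allenyl groups on the rigid trans-decalin, in which C2 is pseudo-equatorial; the orthogonal π bond of the allene is untouched and becomes the exocyclic C5=C16 bond conjugated with C3=C4. Enolate 16 is formed only towards C7 and is hydroxylated in the same flask by the N-sulfonyloxaziridine. The new stereocentre C7 is set by attack on the enolate face turned away from the transannular C3=C4 bond in the conformer delivered by the chair transition state, which corresponds to the 7α-oxygen of the target. The step needs the [3,3] shift to win over alkoxide-induced fragmentation and over a boat transition state; the irreversible conversion of an allene into an enolate plus a conjugated diene, and the diequatorial geometry, should secure this.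

Step 13
Reactants: 17 7α-hydroxy-8-ketone; 18 2-bromopropanoyl bromide
Product: 19 7α-O-(2-bromopropanoyl) ester of 17 (both epimers at the CHBr carbon)
Conditions: pyridine, CH2Cl2, −20 °C
Reagents that add atoms: none
Why: O-Acylation of the secondary α-hydroxy ketone with retention at C7; the configuration of the CHBr carbon is irrelevant because it is erased in step 14.

Step 14
Reactants: 19 7α-O-(2-bromopropanoyl) ester
Product: 20 tris-silyl lactone (8α-OH, 17R; 19,7-olide; 3E,5(16),11-triene)
Conditions: SmI2 (2.5 equiv), THF, −78 °C
Reagents that add atoms: none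
Why: Samarium diiodide-mediated intramolecular Reformatsky reaction: reduction of the C–Br bond and 5-exo addition of the ester enolate to the C8 ketone form C8–C17 and the γ-lactone; attack on the peripheral carbonyl face syn to O7 is the only one that keeps the C6–C7–C8–C9 torsion of the ten-membered ring anti, which gives 8α-OH (trans-fused lactone); the chelated Z-enolate places the C18 methyl syn to the new hydroxyl, which is also the thermodynamic C17 epimer (methyl anti to C9).

Step 15
Reactants: 20 tris-silyl lactone
Product: 21 2β,8α,9β,14α-tetraol lactone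
Conditions: TBAF, AcOH, THF, 40 °C
Reagents that add atoms: none
Why: Fluoride desilylation of the three secondary silyl ethers; buffering with acetic acid avoids retro-aldol opening of the β-hydroxy lactone.

Step 16
Reactants: 21 tetraol lactone
Product: 22 11α,12α-epoxy tetraol lactone
Conditions: mCPBA (1.0 equiv), NaHCO3, CH2Cl2, 0 °C
Reagents that add atoms: 3-chloroperoxybenzoic acid, OOC(=O)c1cccc(Cl)c1
Why: Prilezhaev epoxidation of the most nucleophilic alkene (trisubstituted, not conjugated); the peracid is guided by hydrogen bonding to the homoallylic 14α-hydroxyl and kept off the β face by the C15 methyl, which gives the α-epoxide.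

Step 17
Reactants: 22 epoxy tetraol lactone
Product: 23 2β,9β,14α-triacetate (6-deschloro target)
Conditions: Ac2O, pyridine, DMAP (cat.), CH2Cl2, rt
Reagents that add atoms: acetic anhydride, CC(=O)OC(C)=O
Why: Acetylation of the three secondary alcohols; the hindered tertiary 8-hydroxyl of the β-hydroxy lactone is not acylated under these conditions.

Step 18
Reactants: 23 triacetate
Product: 24 6β-hydroxy triacetate
Conditions: SeO2 (0.5 equiv), t-BuOOH, CH2Cl2, rt
Reagents that add atoms: tert-butyl hydroperoxide (terminal oxidant, oxygen delivered through SeO2), CC(C)(C)OO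
Why: Selenium dioxide allylic hydroxylation (ene reaction, then [2,3] shift) of the 1,1-disubstituted alkene; C6 is the only sp3 allylic position of C5=C16 (C4 is vinylic, C2–H is deactivated by its acetate), and oxygen is delivered with retention to the C6–H anti to the vicinal C7–O bond (β face).

Step 19
Reactants: 24 6β-hydroxy triacetate
Product: 25 CNP0106406.1 (target)
Conditions: hexachloroacetone, PPh3, CH2Cl2, 0 °C
Reagents that add atoms: hexachloroacetone, ClC(Cl)(Cl)C(=O)C(Cl)(Cl)Cl
Why: Appel-type chlorination of the secondary allylic alcohol through its alkoxyphosphonium salt; this reagent pair gives SN2 displacement with inversion and without allylic transposition, so the 6β-alcohol gives the 6α-chloride; the tertiary 8-hydroxyl is too hindered to react.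

## Compound list

1 | (E)-pent-2-enal | CC/C=C/C=O | starting material
2 | (1E,3E)-1-(tert-butyldimethylsilyloxy)penta-1,3-diene | C/C=C/C=C/O[Si](C)(C)C(C)(C)C | intermediate
3 | 2-methoxy-5-methyl-1,4-benzoquinone | COC1=CC(=O)C(C)=CC1=O | starting material
4 | cis-fused enedione (15-Me β, 10-H β, 14-OTBS α, 11-Me α) | COC1=CC(=O)[C@@]2(C)[C@@H](O[Si](C)(C)C(C)(C)C)C=C[C@@H](C)[C@H]2C1=O | intermediate
5 | trans-fused enedione (10-H α) | COC1=CC(=O)[C@@]2(C)[C@@H](O[Si](C)(C)C(C)(C)C)C=C[C@@H](C)[C@@H]2C1=O | intermediate
6 | 14α-hydroxy trans-enedione | COC1=CC(=O)[C@@]2(C)[C@@H](O)C=C[C@@H](C)[C@@H]2C1=O | intermediate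
7 | 2β,9β,14α-triol with C3=C8 methyl enol ether | COC1=C[C@H](O)[C@@]2(C)[C@@H](O)C=C[C@@H](C)[C@@H]2[C@@H]1O | intermediate
8 | tris-TBS ether of 7 | COC1=C[C@H](O[Si](C)(C)C(C)(C)C)[C@@]2(C)[C@@H](O[Si](C)(C)C(C)(C)C)C=C[C@@H](C)[C@@H]2[C@@H]1O[Si](C)(C)C(C)(C)C | intermediate
9 | Δ11(12) isomer of 8 | COC1=C[C@H](O[Si](C)(C)C(C)(C)C)[C@@]2(C)[C@@H](O[Si](C)(C)C(C)(C)C)CC=C(C)[C@@H]2[C@@H]1O[Si](C)(C)C(C)(C)C | intermediate
10 | prop-2-yn-1-ol | C#CCO | starting material
11 | propargyl enol ether (8-O-propargyl analogue of 9) | C#CCOC1=C[C@H](O[Si](C)(C)C(C)(C)C)[C@@]2(C)[C@@H](O[Si](C)(C)C(C)(C)C)CC=C(C)[C@@H]2[C@@H]1O[Si](C)(C)C(C)(C)C | intermediate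
12 | 3α-allenyl 8-ketone (2β,9β,14α-tris-OTBS trans-decalin) | C=C=C[C@H]1[C@H](O[Si](C)(C)C(C)(C)C)[C@@]2(C)[C@@H](O[Si](C)(C)C(C)(C)C)CC=C(C)[C@@H]2[C@H](O[Si](C)(C)C(C)(C)C)C1=O | intermediate
13 | 8-methylene compound | C=C=C[C@H]1[C@H](O[Si](C)(C)C(C)(C)C)[C@@]2(C)[C@@H](O[Si](C)(C)C(C)(C)C)CC=C(C)[C@@H]2[C@H](O[Si](C)(C)C(C)(C)C)C1=C | intermediate
14 | spiro-epoxide (8α-O) | C=C=C[C@H]1[C@H](O[Si](C)(C)C(C)(C)C)[C@@]2(C)[C@@H](O[Si](C)(C)C(C)(C)C)CC=C(C)[C@@H]2[C@H](O[Si](C)(C)C(C)(C)C)[C@]13CO3 | intermediate
15 | 8α-hydroxy-8β-vinyl-3α-allenyl trans-decalin | C=C=C[C@H]1[C@H](O[Si](C)(C)C(C)(C)C)[C@@]2(C)[C@@H](O[Si](C)(C)C(C)(C)C)CC=C(C)[C@@H]2[C@H](O[Si](C)(C)C(C)(C)C)[C@]1(O)C=C | intermediate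
16 | potassium C7=C8 enolate of the ten-membered ketone | [K+].C=C1/C=C/[C@H](O[Si](C)(C)C(C)(C)C)[C@@]2(C)[C@@H](O[Si](C)(C)C(C)(C)C)CC=C(C)[C@@H]2[C@H](O[Si](C)(C)C(C)(C)C)/C([O-])=C/C1 | intermediate
17 | 7α-hydroxy-8-ketone of the bicyclo[8.4.0] core | C=C1/C=C/[C@H](O[Si](C)(C)C(C)(C)C)[C@@]2(C)[C@@H](O[Si](C)(C)C(C)(C)C)CC=C(C)[C@@H]2[C@H](O[Si](C)(C)C(C)(C)C)C(=O)[C@@H](O)C1 | intermediate
18 | 2-bromopropanoyl bromide | CC(Br)C(Br)=O | starting material
19 | 7α-O-(2-bromopropanoyl) ester | C=C1/C=C/[C@H](O[Si](C)(C)C(C)(C)C)[C@@]2(C)[C@@H](O[Si](C)(C)C(C)(C)C)CC=C(C)[C@@H]2[C@H](O[Si](C)(C)C(C)(C)C)C(=O)[C@@H](OC(=O)C(C)Br)C1 | intermediate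
20 | tris-TBS lactone (8α-OH, 17R) | C=C1/C=C/[C@H](O[Si](C)(C)C(C)(C)C)[C@@]2(C)[C@@H](O[Si](C)(C)C(C)(C)C)CC=C(C)[C@@H]2[C@H](O[Si](C)(C)C(C)(C)C)[C@]2(O)[C@@H](C)C(=O)O[C@H]2C1 | intermediate
21 | 2β,8α,9β,14α-tetraol lactone | C=C1/C=C/[C@H](O)[C@@]2(C)[C@@H](O)CC=C(C)[C@@H]2[C@H](O)[C@]2(O)[C@@H](C)C(=O)O[C@H]2C1 | intermediate
22 | 11α,12α-epoxy tetraol lactone | C=C1/C=C/[C@H](O)[C@@]2(C)[C@@H](O)C[C@H]3O[C@@]3(C)[C@@H]2[C@H](O)[C@]2(O)[C@@H](C)C(=O)O[C@H]2C1 | intermediate
23 | 2β,9β,14α-triacetate (6-deschloro target) | C=C1/C=C/[C@H](OC(C)=O)[C@@]2(C)[C@@H](OC(C)=O)C[C@H]3O[C@@]3(C)[C@@H]2[C@H](OC(C)=O)[C@]2(O)[C@@H](C)C(=O)O[C@H]2C1 | intermediate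
24 | 6β-hydroxy triacetate | C=C1/C=C/[C@H](OC(C)=O)[C@@]2(C)[C@@H](OC(C)=O)C[C@H]3O[C@@]3(C)[C@@H]2[C@H](OC(C)=O)[C@]2(O)[C@@H](C)C(=O)O[C@H]2[C@@H]1O | intermediate
25 | CNP0106406.1 | C=C1/C=C/[C@H](OC(C)=O)[C@@]2(C)[C@@H](OC(C)=O)C[C@H]3O[C@@]3(C)[C@@H]2[C@H](OC(C)=O)[C@]2(O)[C@@H](C)C(=O)O[C@H]2[C@H]1Cl | target

## Step count and risks

Total steps: 19. Longest linear sequence: 19 steps (1 to 25); 3, 10 and 18 are purchased and enter at steps 2, 8 and 13.

**Step 12 (key step).** The alkoxide may fragment (cleavage of C3–C8 without C5–C6 bonding) or rearrange through a boat transition state to the (3Z) isomer, because the allene and the flanking silyloxy groups crowd the chair. The α-hydroxy ketone may also undergo an α-ketol shift during the basic hydroxylation. Fallback: alcohol 15 is silylated (TMS-imidazole) to the trimethylsilyl ether F1. F1 is heated without base (mesitylene, 170 °C) to the ten-membered trimethylsilyl enol ether F2 by a neutral siloxy-Cope rearrangement. F2 is oxidised under Rubottom conditions (dimethyldioxirane, −78 °C, then mild desilylation) and returns to the route at 17.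

**Step 2.** Poor regio- or enantiocontrol, because the chiral acid may bind the other quinone carbonyl or discriminate the quinone faces weakly. Fallback: the same steps 2 to 4 run from 3 and 2 with BF3·OEt2 as achiral Lewis acid give 6 as the racemate. This is esterified with (S)-2-methoxy-2-phenylacetic acid (DCC, DMAP), the diastereomers are separated, and the ester of the required enantiomer, F3, is treated with LiAlH4. This cleaves the ester and reduces both carbonyls under the same control as in step 5, and returns to the route at 7.

**Step 7.** Migration of the double bond in the wrong direction (towards C14, giving a silyl enol ether) or onward into the ring fusion, because all three products are thermodynamically reasonable. Fallback from 8: hydroboration–oxidation (9-BBN; NaBO3) gives the 12-alcohol F4. Dess–Martin oxidation gives ketone F5. The more substituted enolate (KH, then PhNTf2) gives the C11=C12 enol triflate F6. Palladium-catalysed formate reduction (Pd(OAc)2, PPh3, Bu3N, HCO2H) returns to the route at 9.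

**Step 10.** Loss of site selectivity, with the peracid attacking the trisubstituted ring-A alkene or the allene instead of the exocyclic methylene. Fallback from 13: osmium-catalysed dihydroxylation (OsO4, NMO), which is more sensitive to steric shielding, gives the 8α,7-diol F7. Selective tosylation of the primary alcohol gives F8, and K2CO3 in methanol closes the epoxide and returns to the route at 14.

**Step 18 (with step 19).** Poor facial selectivity of the C–H hydroxylation, or over-oxidation at C6, because the conformation of the macrocycle around C6 is not secured; step 19 then gives the wrong chloride epimer.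

## Further compounds

F1 | step 12 | trimethylsilyl ether of 15 | C=C=C[C@H]1[C@H](O[Si](C)(C)C(C)(C)C)[C@@]2(C)[C@@H](O[Si](C)(C)C(C)(C)C)CC=C(C)[C@@H]2[C@H](O[Si](C)(C)C(C)(C)C)[C@]1(O[Si](C)(C)C)C=C
F2 | step 12 | ten-membered C7=C8 trimethylsilyl enol ether | C=C1/C=C/[C@H](O[Si](C)(C)C(C)(C)C)[C@@]2(C)[C@@H](O[Si](C)(C)C(C)(C)C)CC=C(C)[C@@H]2[C@H](O[Si](C)(C)C(C)(C)C)/C(O[Si](C)(C)C)=C/C1
F3 | step 2 | (S)-2-methoxy-2-phenylacetate of 6 | COC1=CC(=O)[C@@]2(C)[C@@H](OC(=O)[C@@H](OC)c3ccccc3)C=C[C@@H](C)[C@@H]2C1=O
F4 | step 7 | 12β-alcohol from hydroboration of 8 | COC1=C[C@H](O[Si](C)(C)C(C)(C)C)[C@@]2(C)[C@@H](O[Si](C)(C)C(C)(C)C)C[C@H](O)[C@@H](C)[C@@H]2[C@@H]1O[Si](C)(C)C(C)(C)C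
F5 | step 7 | 12-ketone | COC1=C[C@H](O[Si](C)(C)C(C)(C)C)[C@@]2(C)[C@@H](O[Si](C)(C)C(C)(C)C)CC(=O)[C@@H](C)[C@@H]2[C@@H]1O[Si](C)(C)C(C)(C)C
F6 | step 7 | C11=C12 enol triflate | COC1=C[C@H](O[Si](C)(C)C(C)(C)C)[C@@]2(C)[C@@H](O[Si](C)(C)C(C)(C)C)CC(OS(=O)(=O)C(F)(F)F)=C(C)[C@@H]2[C@@H]1O[Si](C)(C)C(C)(C)C
F7 | step 10 | 8α,7-diol from 13 | C=C=C[C@H]1[C@H](O[Si](C)(C)C(C)(C)C)[C@@]2(C)[C@@H](O[Si](C)(C)C(C)(C)C)CC=C(C)[C@@H]2[C@H](O[Si](C)(C)C(C)(C)C)[C@]1(O)CO
F8 | step 10 | primary tosylate of F7 | C=C=C[C@H]1[C@H](O[Si](C)(C)C(C)(C)C)[C@@]2(C)[C@@H](O[Si](C)(C)C(C)(C)C)CC=C(C)[C@@H]2[C@H](O[Si](C)(C)C(C)(C)C)[C@]1(O)COS(=O)(=O)c1ccc(C)cc1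
A1 | alternative 1 | seco-triene for ring-closing metathesis at C3=C4 | C=CC(=C)[C@H](Cl)[C@@H]1OC(=O)[C@H](C)[C@@]1(O)[C@@H](OC(C)=O)[C@H]1[C@]2(C)O[C@@H]2C[C@H](OC(C)=O)[C@]1(C)[C@@H](OC(C)=O)C=C
A2 | alternative 2 | linear tricycle from two Diels–Alder reactions (8-Br, 4-OAc, 7-OTBS, 14-OTBS) | CC1=C[C@@H](O[Si](C)(C)C(C)(C)C)[C@@]2(Br)C(=O)[C@@H]3[C@H](C)C=C[C@H](O[Si](C)(C)C(C)(C)C)[C@]3(C)C(=O)[C@H]2[C@H]1OC(C)=O
A3 | alternative 3 | seco-aldehyde with 1,3-dichloropropenyl unit for chloroallylation at C6–C7 | ClC/C(=C/Cl)/C=C/[C@H](OC(C)=O)[C@@]1(C)[C@@H](OC(C)=O)C[C@H]2O[C@@]2(C)[C@@H]1[C@H](OC(C)=O)[C@@](O)(C=O)[C@@H](C)C(=O)OC
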